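The rate constants belong to no real substance; the flask was simulated.

The vessel was a closed, stirred flask of J under held gas D, which crossed slowly into solution as G.

    G + J.G → G.J.G (k1 = 4.2 M⁻¹ h⁻¹)
    G.J.G → L (k2 = 1.6 × 10⁻⁴ h⁻¹)
    D ⇌ G, rate k3*(csat - [G]) (k3 = 0.064 h⁻¹, csat = 28 mM)
    J.G → Q (k4 = 0.50 h⁻¹)
    J + G → J.G (k5 = 3.8 M⁻¹ h⁻¹)

| setting | birch | larch | ash | maple |
|---|---|---|---|---|
| J | 0.015 M | 0.050 M | 0.15 M | 0.50 M |
| D | 28 mM (held) | 28 mM (held) | 28 mM (held) | 28 mM (held) |
| time | 8.0 h | 8.0 h | 8.0 h | 8.0 h |

- at the start none of G is dissolved
- "hardly changes" means that all values lie within two and a half points (for a concentration: within two and a half percent of the largest)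
- run time (birch): 8.0 h

- [G.J.G] at the end for birch, larch, ash, maple, in this order
- the course of these numbers from the first flask to the last (rises, then falls / falls, then rises / rises all the way / hardly changes / falls all the way)

I began by dividing the rate at which G.J.G forms by the rate at which Q forms. Both draw on J.G, so J.G and time dropped out: G.J.G gained per Q gained equals [G] times 4.2 M⁻¹ h⁻¹ over 0.50 h⁻¹. That ratio of constants, 8.40 M⁻¹, I called the branching number; multiplied by [G], it gives the selectivity factor between the two exits of J.G, which changes as G changes.

Next I asked which constants had to be good. In birch, G.J.G had a half-life of 180 d against L, longer than the run of 8.0 h, so that constant made no difference there. In maple, G relaxed within 0.509 h, shorter than the run, so I set the inflow of G equal to its uptake by J. Maple's fraction of G.J.G then went as the square of the transfer coefficient and of the saturation level: a percent error in either counted 2 percent. In maple, a percent error in the constants of either addition, or of the loss to Q, counted about one.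

Then I took the numbers. I put maple's G at 9.12 × 10⁻⁴ M, so I reckoned G.J.G per Q at 0.766%. After a lag of 2.00 h for J.G to build up, the Q fraction came to 2.08%. That made the G.J.G fraction 0.0159% of the charge, or 7.97 × 10⁻⁵ M. My reckoning stopped there, because birch's G relaxed in 8.26 h, longer than the run.

The forecast gave 8.600 × 10⁻⁵ M, 1.900 × 10⁻⁴ M, 1.600 × 10⁻⁴ M and 7.200 × 10⁻⁵ M, a course that rises, then falls, on the ground that “Low J therefore makes too little J.G, and high J eats the G down to a very low level”. Its maple value lay below mine.

The flasks ended at 8.52 × 10⁻⁵ M, 1.65 × 10⁻⁴ M, 1.58 × 10⁻⁴ M and 7.26 × 10⁻⁵ M, a course that rises, then falls. Maple held 0.0145% of its charge as G.J.G, with G at 9.16 × 10⁻⁴ M after 4.00 h and 9.27 × 10⁻⁴ M after 8.00 h. The branching number times that last G and maple's Q fraction of 1.90% gave 0.0148%. In ash, the same product with G at 0.00289 M and Q at 4.73% gave 0.115%, and ash held 0.105%.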